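The seven-membered carbocycle (C1, C5, C6, C7, C8, C9, C10; xanthane numbering) is cut into a three-carbon unit C10–C1–C5, with oxygen on its central atom C1, and a four-carbon unit C9–C8–C7–C6, with oxygen on both ends. This is the pattern of an oxyallyl cation–furan (4+3) cycloaddition. A chiral alkoxy-substituted silyloxyallyl cation, released from the silyl enol ether of a mixed α-keto acetal, and a 3-substituted furan should give the C9–C10 and C5–C6 bonds, the ring and the C5 and C6 stereocentres in one operation. The oxygen bridge of the adduct later becomes the lactone oxygen on C6.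

Key step: step 3

Atom labels: the xanthane numbering of the target is used for every intermediate (ring C1, C5–C10; C14 = CH3 on C10; lactone C6–O–C12(=O)–C11(=C13)–C7; side chain C2(=O)–C3=C4–C15).
Assumption: the (S)-1-phenylethyl group is taken to shield the Re face of the alkoxy-bearing cation terminus (C5), so that the furan adds to its Si face; if the sense were opposite, the (R)-alcohol would be used.
Assumption: compounds 1, 5, 18 and 23 are taken as catalogue compounds.

Step 1
Reactants: 1 1,1-dimethoxybutan-2-one; 2 (S)-1-phenylethanol
Product: 3 1-methoxy-1-[(S)-1-phenylethoxy]butan-2-one (both acetal epimers)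
Conditions: 1 (3 equiv), PPTS (cat.), cyclohexane, 80 °C, 5 Å molecular sieves (removal of MeOH)
Reagents that add atoms: none
Why: Acid-catalysed transacetalization exchanges one methoxy group for the chiral alkoxy group that later controls the cycloaddition; the acetal carbon forms as both epimers, which is irrelevant because it becomes trigonal in step 3.

Step 2
Reactants: 3 mixed acetal
Product: 4 (Z)-1-methoxy-1-[(S)-1-phenylethoxy]-2-(triethylsilyloxy)but-2-ene
Conditions: LiN(i-Pr)2, THF, −78 °C; then Et3SiCl, −78 °C → rt
Reagents that add atoms: chlorotriethylsilane, CC[Si](Cl)(CC)CC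
Why: Kinetic enolization at the ethyl CH2 and O-silylation (silyl enol ether formation) give the oxyallyl cation precursor; the double-bond geometry is inconsequential because C10 becomes trigonal again in step 6.

Step 3
Reactants: 4 silyl enol ether; 5 methyl 2-(furan-3-yl)acetate
Product: 6 oxygen-bridged cycloadduct (8-oxabicyclo[3.2.1]oct-6-en-3-one: ketone C1, (S)-1-phenylethoxy on C5 anti to the oxygen bridge, CH3 on C10, CH2CO2Me on alkene carbon C7, oxygen bridge C6–O–C9)
Conditions: 5 (2 equiv), Me3SiOTf (0.2 equiv), CH2Cl2, −95 °C
Reagents that add atoms: none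
Why: Me3SiOTf removes the methoxy group of 4 to give a W-shaped (S)-1-phenylethoxy-substituted 2-silyloxyallyl cation, which should add to the furan in a stepwise cationic (4+3) cycloaddition; the closest known reaction type is the oxyallyl cation–furan cycloaddition of α-alkoxy silyl enol ether acetals. The oxocarbenium carbon C5 bonds first to the more nucleophilic furan α-carbon next to the side chain (future C6), and the enol silane carbon C10 then closes onto the other furan α-carbon (future C9); this second bond closes the cycloheptenone ring and with it the oxygen-bridged tetrahydropyranone ring in a suprafacial (4+3) sense. C6 and C9 arise cis on one furan face, and their absolute configuration is set by the auxiliary, whose phenyl group shields the Re face of C5; the C5 alkoxy group takes the equatorial position anti to the oxygen bridge (compact transition state, also the thermodynamic epimer). The C10 methyl configuration is immaterial because C10 becomes trigonal in step 6. The step needs regioselectivity (alkoxy carbon to the substituted side of the furan), which the match of the most electrophilic cation terminus with the most nucleophilic furan position should secure, and facial selectivity, which the auxiliary should secure at −95 °C.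

Step 4
Reactants: 6 cycloadduct
Product: 7 bicyclic hydroxy keto ester (C5–OH, saturated C7–C8, CH2CO2Me on C7 anti to the oxygen bridge)
Conditions: H2 (1 atm), 10% Pd/C, EtOAc/MeOH, rt
Reagents that add atoms: none
Why: Heterogeneous hydrogenation adds H2 to the strained alkene from the exo face (the face of the oxygen bridge), which places the CH2CO2Me arm on C7 anti to the C6–O bond (sets C7), and hydrogenolysis of the benzylic ether removes the auxiliary in the same operation.

Step 5
Reactants: 7 bicyclic hydroxy keto ester
Product: 8 C5 tert-butyldimethylsilyl ether of 7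
Conditions: t-BuMe2SiOTf, 2,6-lutidine, CH2Cl2, −78 → 0 °C
Reagents that add atoms: tert-butyldimethylsilyl trifluoromethanesulfonate, CC(C)(C)[Si](C)(C)OS(=O)(=O)C(F)(F)F
Why: Silyl ether protection of the secondary alcohol gives an α-silyloxy ketone that tolerates the basic and oxidizing steps that follow; no stereocentre is touched.

Step 6
Reactants: 8 bicyclic silyloxy keto ester
Product: 9 enone lactone (cyclohept-2-enone C1(=O)–C10(CH3)=C9, trans-fused γ-lactone C6–O–C12(=O)–C11H2–C7, C5–OTBS)
Conditions: DBU, CH2Cl2, 0 °C → rt
Reagents that add atoms: none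
Why: Base-induced β-elimination (E1cB, retro-oxa-Michael) of the C9–O bond from the C10 enolate opens the bridge, and the C6 alkoxide closes the trans-fused γ-lactone on the ester (5-exo-trig), which makes this pathway irreversible while opening on the C5 side is reversible; C6 keeps its configuration because its C–O bond is not broken.

Step 7
Reactants: 9 enone lactone
Product: 11 C9 hydroxy ketone (C1 ketone; C9 and C10 not controlled), via C9 pinacol boronate 10 (not isolated)
Conditions: B2pin2, CuCl (5 mol %), DPEphos (5 mol %), NaOt-Bu (10 mol %), MeOH, THF, rt; then NaBO3·4H2O, THF/H2O, rt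
Reagents that add atoms: bis(pinacolato)diboron, CC1(C)OB(OC1(C)C)B1OC(C)(C)C(C)(C)O1 (boron of 10 only); sodium perborate, [Na+].[Na+].O[B-]1(O)OO[B-](O)(O)OO1 (oxygen on C9)
Why: Copper-catalysed conjugate borylation of the enone and oxidative C–B cleavage return an oxygen to C9 (net β-hydroxylation); C9 and C10 form without reliable control, which is tolerated because C9 is oxidized in step 12 and C10 is equilibrated in step 14.

Step 8
Reactants: 11 C9 hydroxy ketone
Product: 12 C1 exocyclic methylene compound
Conditions: Zn, CH2Br2, TiCl4, THF/CH2Cl2, 0 °C → rt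
Reagents that add atoms: dibromomethane, BrCBr
Why: The non-basic Lombardo methylenation converts the hindered, enolizable ketone into the exocyclic alkene without β-elimination and leaves the lactone untouched; no stereocentre is formed.

Step 9
Reactants: 12 exocyclic methylene lactone
Product: 13 Mannich base (CH2NMe2 on C11, both C11 epimers)
Conditions: LiN(i-Pr)2 (2.5 equiv), THF, −78 °C; then CH2=NMe2+ I−, −78 → 0 °C
Reagents that add atoms: N,N-dimethylmethyleneiminium iodide, C=[N+](C)C.[I-]
Why: The lactone enolate, the only enolizable carbonyl left, is aminomethylated with Eschenmoser's salt (Mannich reaction), which stores the future C13 methylene as an amine that survives the osmylation; the C11 centre is removed in step 11.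

Step 10
Reactants: 13 Mannich base
Product: 14 amino triol (tertiary C1–OH trans to the C5 oxygen, C2H2–OH)
Conditions: OsO4 (5 mol %), N-methylmorpholine N-oxide, acetone/H2O, rt
Reagents that add atoms: N-methylmorpholine N-oxide, C[N+]1([O-])CCOCC1; water, O; osmium tetroxide as the catalytic oxygen carrier, O=[Os](=O)(=O)=O
Why: Upjohn dihydroxylation of the only alkene should occur anti to the allylic C5 silyloxy group (Kishi's empirical rule, the bulky silyl ether shielding its own face), which places the C1 hydroxyl trans to the C5 oxygen as the target requires.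

Step 11
Reactants: 14 amino triol
Product: 16 α-methylene lactone triol, via trimethylammonium iodide 15 (not isolated)
Conditions: MeI, CH2Cl2/MeOH, rt; then aq NaHCO3, rt
Reagents that add atoms: none
Why: N-Methylation and mild base-induced loss of trimethylamine through the lactone enolate (Hofmann-type E1cB elimination) unveil the α-methylene lactone; no stereocentre of the target is affected.

Step 12
Reactants: 16 α-methylene lactone triol
Product: 17 keto hydroxy aldehyde (C9 ketone, C1(OH)–CHO)
Conditions: SO3·pyridine, DMSO, i-Pr2NEt, CH2Cl2, 0 °C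
Reagents that add atoms: none
Why: Parikh–Doering oxidation converts the primary alcohol into the aldehyde and the C9 alcohol into the ketone while the tertiary C1 hydroxyl cannot react; oxidizing C9 here prevents lactol formation with the new aldehyde.

Step 13
Reactants: 17 keto hydroxy aldehyde; 18 (E)-1-bromoprop-1-ene
Product: 19 allylic alcohol (C2–OH, both epimers; (E)-propenyl group)
Conditions: CrCl2 (6 equiv), NiCl2 (2 mol %), DMSO, rt
Reagents that add atoms: none
Why: The Nozaki–Hiyama–Kishi reaction adds the (E)-propenylchromium reagent chemoselectively to the aldehyde in the presence of the ketone and the lactone with retention of the alkene geometry; the C2 carbinol is a mixture and is oxidized in step 14.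

Step 14
Reactants: 19 allylic alcohol
Product: 21 diketone silyl ether (crotonoyl group on C1, natural C10 configuration), via C10-epimeric diketone mixture 20 (not isolated)
Conditions: Dess–Martin periodinane, NaHCO3, CH2Cl2, 0 °C → rt; then DBU (0.1 equiv), CH2Cl2, 0 °C
Reagents that add atoms: none
Why: Dess–Martin oxidation of the allylic C2 alcohol gives the enone (the tertiary C1–OH is inert), and brief treatment with DBU equilibrates the enolizable C10 centre to the epimer with CH3 trans to the bulky crotonoyl group on C1 (thermodynamic control, expected to be the natural configuration).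

Step 15
Reactants: 21 diketone silyl ether
Product: 22 C5 alcohol
Conditions: HF·pyridine, THF/pyridine, 0 °C → rt
Reagents that add atoms: none
Why: Fluoride-mediated cleavage of the silyl ether under buffered conditions frees the C5 hydroxyl without touching the enone, the α-methylene lactone or the base-sensitive β-hydroxy ketone.

Step 16
Reactants: 22 C5 alcohol; 23 (R)-2-methylbutanoic acid
Product: 24 CNP0153197.3 (target)
Conditions: 23 (1.5 equiv), EDC·HCl, DMAP (cat.), CH2Cl2, 0 °C → rt
Reagents that add atoms: none
Why: Steglich esterification acylates the only secondary hydroxyl (the tertiary C1–OH is unreactive) with retention at C5 and, at low temperature with catalytic DMAP, without racemization of the (R)-2-methylbutanoyl centre.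

Compound list
1 | 1,1-dimethoxybutan-2-one | CCC(=O)C(OC)OC | starting material
2 | (S)-1-phenylethanol | C[C@H](O)c1ccccc1 | starting material
3 | 1-methoxy-1-[(S)-1-phenylethoxy]butan-2-one (both acetal epimers) | CCC(=O)C(OC)O[C@@H](C)c1ccccc1 | intermediate
4 | (Z)-1-methoxy-1-[(S)-1-phenylethoxy]-2-(triethylsilyloxy)but-2-ene | C/C=C(\O[Si](CC)(CC)CC)C(OC)O[C@@H](C)c1ccccc1 | intermediate
5 | methyl 2-(furan-3-yl)acetate | COC(=O)Cc1ccoc1 | starting material
6 | cycloadduct: 8-oxabicyclo[3.2.1]oct-6-en-3-one with (S)-1-phenylethoxy on C5 (5S, anti to the bridge), C6 (R), CH3 on C10, CH2CO2Me on C7 | O=C1[C@H](C)[C@@H]2C=C(CC(=O)OC)[C@@H](O2)[C@@H]1O[C@@H](C)c3ccccc3 | intermediate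
7 | bicyclic hydroxy keto ester (C5–OH, CH2CO2Me on C7 anti to the bridge) | O=C1[C@H](C)[C@@H]2C[C@H](CC(=O)OC)[C@@H](O2)[C@@H]1O | intermediate
8 | C5 tert-butyldimethylsilyl ether of 7 | O=C1[C@H](C)[C@@H]2C[C@H](CC(=O)OC)[C@@H](O2)[C@@H]1O[Si](C)(C)C(C)(C)C | intermediate
9 | enone lactone (C1 ketone, C9=C10, trans-fused γ-lactone, C5–OTBS) | O=C1C(C)=CC[C@@H]2CC(=O)O[C@H]2[C@@H]1O[Si](C)(C)C(C)(C)C | intermediate
10 | C9 pinacol boronate (C9, C10 not controlled) | O=C1C(C)C(B3OC(C)(C)C(C)(C)O3)C[C@@H]2CC(=O)O[C@H]2[C@@H]1O[Si](C)(C)C(C)(C)C | intermediate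
11 | C9 hydroxy ketone (C9, C10 not controlled) | O=C1C(C)C(O)C[C@@H]2CC(=O)O[C@H]2[C@@H]1O[Si](C)(C)C(C)(C)C | intermediate
12 | C1 exocyclic methylene compound | C=C1C(C)C(O)C[C@@H]2CC(=O)O[C@H]2[C@@H]1O[Si](C)(C)C(C)(C)C | intermediate
13 | Mannich base (CH2NMe2 on C11) | C=C1C(C)C(O)C[C@@H]2C(CN(C)C)C(=O)O[C@H]2[C@@H]1O[Si](C)(C)C(C)(C)C | intermediate
14 | amino triol (C1–OH trans to C5–O; C2H2–OH) | OC[C@]1(O)C(C)C(O)C[C@@H]2C(CN(C)C)C(=O)O[C@H]2[C@@H]1O[Si](C)(C)C(C)(C)C | intermediate
15 | trimethylammonium iodide of 14 | OC[C@]1(O)C(C)C(O)C[C@@H]2C(C[N+](C)(C)C)C(=O)O[C@H]2[C@@H]1O[Si](C)(C)C(C)(C)C.[I-] | intermediate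
16 | α-methylene lactone triol | OC[C@]1(O)C(C)C(O)C[C@@H]2C(=C)C(=O)O[C@H]2[C@@H]1O[Si](C)(C)C(C)(C)C | intermediate
17 | keto hydroxy aldehyde (C9 ketone, C1(OH)–CHO; C10 not controlled) | O=C[C@]1(O)C(C)C(=O)C[C@@H]2C(=C)C(=O)O[C@H]2[C@@H]1O[Si](C)(C)C(C)(C)C | intermediate
18 | (E)-1-bromoprop-1-ene | C/C=C/Br | starting material
19 | allylic alcohol (C2–OH epimers, (E)-propenyl) | C/C=C/C(O)[C@]1(O)C(C)C(=O)C[C@@H]2C(=C)C(=O)O[C@H]2[C@@H]1O[Si](C)(C)C(C)(C)C | intermediate
20 | diketone, mixture of C10 epimers | C/C=C/C(=O)[C@]1(O)C(C)C(=O)C[C@@H]2C(=C)C(=O)O[C@H]2[C@@H]1O[Si](C)(C)C(C)(C)C | intermediate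
21 | diketone silyl ether, natural C10 configuration | C/C=C/C(=O)[C@]1(O)[C@@H](C)C(=O)C[C@@H]2C(=C)C(=O)O[C@H]2[C@@H]1O[Si](C)(C)C(C)(C)C | intermediate
22 | C5 alcohol (de-silylated 21) | C/C=C/C(=O)[C@]1(O)[C@@H](C)C(=O)C[C@@H]2C(=C)C(=O)O[C@H]2[C@@H]1O | intermediate
23 | (R)-2-methylbutanoic acid | CC[C@@H](C)C(=O)O | starting material
24 | CNP0153197.3 | C=C1C(=O)O[C@@H]2[C@@H]1CC(=O)[C@H](C)[C@@](O)(C(=O)/C=C/C)[C@H]2OC(=O)[C@H](C)CC | target

Total step count: 16. Longest linear sequence: 16 steps (from 1; compounds 2, 5, 18 and 23 enter as purchased fragments).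

Steps most likely to fail

Step 3. The unsymmetrical furan may bond in the reverse orientation (arm ending on C8), or facial control by the auxiliary may erode with the hindered partner. The fallback sets out from 4 and returns at 7. The cycloaddition is run with furan itself under the same conditions, the case with the firmest precedent, to give the parent cycloadduct F1. BCl3 (CH2Cl2, −78 °C) removes the auxiliary without touching the alkene to give the hydroxy ketone F2. Ethyl vinyl ether and NBS (CH2Cl2, −40 °C) give the bromoacetal F3. Bu3SnH/AIBN (benzene, 80 °C) then closes a six-membered ring by 6-exo radical cyclization, which delivers the two-carbon arm from the C5 oxygen to C7 only and to the endo face only, giving the tricyclic ethyl acetal F4. Jones reagent (CrO3, H2SO4, acetone, 0 °C) gives the bridged δ-lactone F5, and acid-catalysed methanolysis (AcCl, MeOH) opens it to 7.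

Step 6. Enolization toward C5 may compete, and product 9 may lose its C6 acyloxy group by a second β-elimination under the amine base. The fallback sets out from 8 and returns at 9, and separates the events. Kinetic deprotonation on the C10 side (LiN(i-Pr)2, Me3SiCl, THF, −78 °C) gives the trimethylsilyl enol ether F6. Catalytic Me3SiOTf (CH2Cl2, −78 °C) opens the bridge with silyl transfer to the C6 oxygen under non-basic conditions to give the enone silyl ether F7. PPTS in MeOH cleaves the trimethylsilyl ether and the free C6 hydroxyl lactonizes to 9.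

Step 10. Osmylation may take place from the face syn to the C5 silyloxy group if the C10 methyl group overrides the silyl ether. The fallback sets out from 13 and returns at 14, and uses a stereocomplementary two-stage sequence. Epoxidation of the trifluoroacetate salt of 13 with mCPBA (CH2Cl2, 0 °C) from that same face gives the spiro-epoxide F8. Dilute HClO4 in THF/H2O opens it at the tertiary carbon C1 with inversion, which places the C1 hydroxyl trans to the C5 oxygen and gives 14.

Further compounds
F1 | step 3 | parent cycloadduct (6 without the CH2CO2Me arm) | O=C1[C@H](C)[C@@H]2C=C[C@@H](O2)[C@@H]1O[C@@H](C)c3ccccc3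
F2 | step 3 | hydroxy ketone (auxiliary removed, alkene kept) | O=C1[C@H](C)[C@@H]2C=C[C@@H](O2)[C@@H]1O
F3 | step 3 | bromoacetal (C5–O–CH(OEt)CH2Br) | O=C1[C@H](C)[C@@H]2C=C[C@@H](O2)[C@@H]1OC(CBr)OCC
F4 | step 3 | tricyclic ethyl acetal (C5–O–CH(OEt)–CH2–C7) | O=C1[C@H](C)[C@@H]2C[C@@H]3CC(OCC)O[C@H]1[C@@H]3O2
F5 | step 3 | bridged δ-lactone (C5–O–C(=O)–CH2–C7) | O=C1[C@H](C)[C@@H]2C[C@@H]3CC(=O)O[C@H]1[C@@H]3O2
F6 | step 6 | trimethylsilyl enol ether of 8 (C1=C10) | CC1=C(O[Si](C)(C)C)[C@@H](O[Si](C)(C)C(C)(C)C)[C@@H]2O[C@H]1C[C@@H]2CC(=O)OC
F7 | step 6 | ring-opened enone with C6 trimethylsilyl ether | O=C1C(C)=CC[C@H](CC(=O)OC)[C@@H](O[Si](C)(C)C)[C@@H]1O[Si](C)(C)C(C)(C)C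
F8 | step 10 | spiro-epoxide of 13 (oxygen syn to the C5 silyloxy group) | C1O[C@@]12C(C)C(O)C[C@@H]3C(CN(C)C)C(=O)O[C@H]3[C@@H]2O[Si](C)(C)C(C)(C)C
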